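**Plan**
- Cuts: the ring bonds C1–C6 and C2–C3 (numbering of 3-henicosyl-2-hydroxy-5-methoxycyclohexa-2,5-diene-1,4-dione) are cut together, which releases C1/C2 as oxalyl chloride; then the O–Si bond, the C(=O)–C(OMe) bond to a 1-methoxyvinyl anion, and the amide C–N bond back to tricosanoic acid.
- Enabling feature: C1 (C=O) and C2 (C–OH) are vicinal and both at the carboxylic acid oxidation level. Their neighbours C6–H and C3–chain are the two ends of the four-carbon unit C6=C5(OMe)–C4(=O)–C3, which as its silyl dienol ether is a 2,3-dioxygenated 1,3-diene that is nucleophilic at both termini.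
- Forward: the chain is joined first (C23 acid → Weinreb amide → α-methoxy enone → silyl dienol ether). The single ring arises last, in one [4+2] double C-acylation that also sets the oxidation level and the OMe/OH pattern.
- Stereochemistry: the target has no stereocentre; the (Z) enol ether geometry of the diene is incidental and vanishes in the quinone.

Key step: step 4

Remark: the side chain is read as unbranched henicosyl (21 carbons) and the quinone is drawn as the 2-hydroxy-1,4-dione tautomer of the given SMILES.

**Step 1**
Reactants: 1 tricosanoic acid
Product: 3 N-methoxy-N-methyltricosanamide, via acyl imidazole 2 (not isolated)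
Conditions: CDI, THF, 50 °C; then MeNHOMe·HCl, rt
Reagents that add atoms: N,O-dimethylhydroxylamine hydrochloride, CNOC.Cl
Why: Activation of the acid as its acyl imidazole followed by aminolysis is a standard amide coupling (Weinreb amide synthesis) that tolerates the poorly soluble long-chain acid in warm THF.

**Step 2**
Reactants: 3 N-methoxy-N-methyltricosanamide; 4 methyl vinyl ether (lithiated in the flask)
Product: 6 2-methoxypentacos-1-en-3-one, via lithium hemiaminal chelate 5 (not isolated)
Conditions: 4 (excess), t-BuLi, THF, −78 → 0 °C; then 3 in THF, −78 → 0 °C; H2O quench at 0 °C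
Reagents that add atoms: none
Why: Weinreb ketone synthesis: 1-methoxyvinyllithium (CH2=C(OMe)Li), made by α-lithiation of methyl vinyl ether, should add only once because the chelated tetrahedral adduct 5 persists until the neutral aqueous quench, which also spares the acid-labile enol ether.

**Step 3**
Reactants: 6 2-methoxypentacos-1-en-3-one
Product: 7 tert-butyl{[(3Z)-2-methoxypentacosa-1,3-dien-3-yl]oxy}dimethylsilane
Conditions: TBSOTf, Et3N, CH2Cl2, 0 °C; cold aq. NaHCO3 work-up, filtration through Et3N-deactivated silica
Reagents that add atoms: tert-butyldimethylsilyl trifluoromethanesulfonate (TBSOTf), CC(C)(C)[Si](C)(C)OS(=O)(=O)C(F)(F)F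
Why: Soft enolisation of a vinyl ketone with a silyl triflate and a tertiary amine is the standard route to 2-silyloxy-1,3-dienes; only the chain CH2 carries α-hydrogens, so the regiochemistry is unambiguous, and the (Z) enol ether is expected but its geometry is irrelevant later.

**Step 4**
Reactants: 7 tert-butyl{[(3Z)-2-methoxypentacosa-1,3-dien-3-yl]oxy}dimethylsilane; 8 oxalyl chloride
Product: 10 3-henicosyl-2-hydroxy-5-methoxycyclohexa-2,5-diene-1,4-dione (target), via acid chloride 9 (not isolated)
Conditions: 8 (1.0 equiv, slow addition), 2,6-di-tert-butyl-4-methylpyridine (1.1 equiv), CH2Cl2 (0.02 M), −40 °C → rt; dilute aq. HCl work-up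
Reagents that add atoms: none
Why: Proposed new method: silylation has turned the ketone carbon of 6 into a donor, so both termini of diene 7 (the methoxyvinyl CH2 and the chain-bearing CH) are enol ether β-carbons, and the symmetrical 1,2-dielectrophile 8 should C-acylate them in turn, first the unhindered methoxyvinyl CH2 (proton taken up by the pyridine base) to give 9 and then, within the molecule, the silyl enol ether carbon with loss of TBSCl, after which enolisation towards the chain-bearing carbon delivers the hydroxyquinone at the correct oxidation level without any redox step. The closest known reaction types are the uncatalysed C-acylation of alkyl enol ethers by oxalyl chloride to 4-alkoxy-2-oxobut-3-enoyl chlorides and the cyclisation of 1,3-bis(silyl enol ethers) with oxalyl chloride, whereas a twofold C-acylation of a 2,3-dioxygenated 1,3-diene to a quinone is not established. The only ring closes by a 6-(enolendo)-exo-trig acylation, which needs the acyl group cis to the silyloxyvinyl carbon on the new vinylogous ester double bond; this is the expected E isomer and the push-pull alkene can equilibrate in any case. No stereocentre is formed and the enol ether geometry of 7 disappears in the quinone. The step needs carbon rather than oxygen acylation, a 1:1 union and the right placing of OMe and OH: the methyl ether cannot be O-acylated, the silyl ether oxygen of 9 could only close a seven-membered ring, high dilution with one equivalent of 8 disfavours twofold intermolecular acylation, and because 8 is symmetrical the two oxygen substituents alone (methyl kept, silyl lost) decide that OMe ends next to the ring CH and OH next to the chain.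

**Compound list**
1 | tricosanoic acid | CCCCCCCCCCCCCCCCCCCCCCC(=O)O | starting material
2 | 1-(1H-imidazol-1-yl)tricosan-1-one (acyl imidazole) | CCCCCCCCCCCCCCCCCCCCCCC(=O)n1ccnc1 | intermediate (not isolated)
3 | N-methoxy-N-methyltricosanamide | CCCCCCCCCCCCCCCCCCCCCCC(=O)N(C)OC | intermediate
4 | methyl vinyl ether (methoxyethene) | COC=C | starting material
5 | lithium 2-methoxy-3-[methoxy(methyl)amino]pentacos-1-en-3-olate (hemiaminal chelate) | CCCCCCCCCCCCCCCCCCCCCCC([O-])(N(C)OC)C(=C)OC.[Li+] | intermediate (not isolated)
6 | 2-methoxypentacos-1-en-3-one | CCCCCCCCCCCCCCCCCCCCCCC(=O)C(=C)OC | intermediate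
7 | tert-butyl{[(3Z)-2-methoxypentacosa-1,3-dien-3-yl]oxy}dimethylsilane | CCCCCCCCCCCCCCCCCCCCC/C=C(\O[Si](C)(C)C(C)(C)C)C(=C)OC | intermediate
8 | oxalyl chloride | O=C(Cl)C(=O)Cl | starting material
9 | (3E,5Z)-5-[(tert-butyldimethylsilyl)oxy]-4-methoxy-2-oxoheptacosa-3,5-dienoyl chloride | CCCCCCCCCCCCCCCCCCCCC/C=C(\O[Si](C)(C)C(C)(C)C)/C(OC)=C\C(=O)C(=O)Cl | intermediate (not isolated)
10 | 3-henicosyl-2-hydroxy-5-methoxycyclohexa-2,5-diene-1,4-dione | CCCCCCCCCCCCCCCCCCCCCC1=C(O)C(=O)C=C(OC)C1=O | target

Total step count: 4
Longest linear sequence: 4 steps (1 → 3 → 6 → 7 → 10)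

**Steps most likely to fail**

Step 4 (proposed new method). The ring may close through the enolic oxygen to a five-membered lactone if the silyl enol ether terminus is acylated first. Twofold intermolecular acylation with oligomerisation, or loss of the silyl group before the second acylation, could also divert the material. The fallback uses known chemistry, sets out from 6 and comes back at 10. Enone 6 is hydrolysed with dilute aqueous HCl in THF to pentacosane-2,3-dione F1. F1 is added slowly to diethyl oxalate and NaOEt in EtOH/THF (0 °C → reflux, then aq. HCl), so that a twofold crossed Claisen condensation at the methyl and the methylene group flanking the diketone closes the same two ring bonds and gives 3-henicosyl-2,5-dihydroxycyclohexa-2,5-diene-1,4-dione F2. Acid-catalysed etherification (MeOH, cat. H2SO4, reflux) should then methylate the vinylogous acid hydroxyl next to the ring CH in preference to the one flanked by the chain, giving 10.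

Step 3. The amine may add in conjugate fashion to the silyl-activated captodative enone, and the silyl or methyl enol ether may be cleaved hydrolytically during isolation. The fallback masks the enol ether during enolisation, sets out from 6 and comes back at 7. Acid-catalysed addition of methanol (MeOH, HC(OMe)3, cat. pyridinium p-toluenesulfonate) converts 6 into 2,2-dimethoxypentacosan-3-one F3, which no longer contains a Michael acceptor. Base-only enol silylation (KN(SiMe3)2, TBSCl, THF, −78 °C) gives tert-butyl{[(3Z)-2,2-dimethoxypentacos-3-en-3-yl]oxy}dimethylsilane F4. Elimination of one methoxy group from the ketal (TMSOTf, i-Pr2NEt, CH2Cl2, −20 → 0 °C) then regenerates the methyl enol ether and gives 7.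

Step 2. The waxy amide may precipitate at low temperature so that addition stays incomplete, and the enol ether may hydrolyse during work-up. The fallback brings in the terminal CH2 by olefination instead of a vinyl anion, sets out from 3 and comes back at 6. Lithiated diethyl (methoxymethyl)phosphonate (2 equiv, LiN(i-Pr)2, THF, −78 °C) is acylated by amide 3 to give racemic diethyl (1-methoxy-2-oxotetracosyl)phosphonate F5. Horner–Wadsworth–Emmons methylenation with aqueous formaldehyde and K2CO3 then gives 6.

**Further compounds**
F1 | step 4 | pentacosane-2,3-dione | CCCCCCCCCCCCCCCCCCCCCCC(=O)C(C)=O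
F2 | step 4 | 3-henicosyl-2,5-dihydroxycyclohexa-2,5-diene-1,4-dione | CCCCCCCCCCCCCCCCCCCCCC1=C(O)C(=O)C=C(O)C1=O
F3 | step 3 | 2,2-dimethoxypentacosan-3-one | CCCCCCCCCCCCCCCCCCCCCCC(=O)C(C)(OC)OC
F4 | step 3 | tert-butyl{[(3Z)-2,2-dimethoxypentacos-3-en-3-yl]oxy}dimethylsilane | CCCCCCCCCCCCCCCCCCCCC/C=C(\O[Si](C)(C)C(C)(C)C)C(C)(OC)OC
F5 | step 2 | diethyl (1-methoxy-2-oxotetracosyl)phosphonate (racemic) | CCCCCCCCCCCCCCCCCCCCCCC(=O)C(OC)P(=O)(OCC)OCC
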